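## Plan

- **Cuts, in retrosynthetic order:** the three phenols are masked as MOM ethers. Then the C3–C4 bond of ring C is cut, then the O1–C2 ether bond, and finally on ring B the 4'-O–CH3 bond and the C5'–C(CH3)2 bond. The last cut leads back to a 4'-O-prenyl ether.
- **Enabling feature:** in ring C the carbonyl carbon C4 and the carbinol carbon C3 are direct neighbours and both carry oxygen. Both therefore map onto carbonyl carbons of like polarity, the ring-A formyl group and the ring-B aroyl group. The C8a–O1–C2 tether holds them in a 1,6 relationship, and a carbene reverses the polarity of the formyl carbon.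
- **Forward order:** gallacetophenone (ring B) is O-prenylated, MOM-protected, rearranged, O-methylated and α-brominated. It is joined through O1–C2 to 4-O-MOM-protected 2,4-dihydroxybenzaldehyde (ring A). Ring C is the only ring made and closes last. The MOM helpers, which keep acidic protons away from the carbene, are then removed.
- **Stereochemistry:** the only stereocenter, C3 (R; OH > C4 > C2 > C1'), is set in the ring closure by a chiral triazolylidene. It is fully substituted, so it cannot epimerise by enolisation afterwards.

Key step: step 8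

Assumption: the sense of induction in step 8 is inferred from the usual model for aminoindanol-derived triazolylidenes (E-enaminol, one face shielded by the indane). If the first run shows the opposite sense, the equally available (5aS,10bR) antipode of the catalyst is used and nothing else changes.

## Route

Step 1
Reactants: 1 2',3',4'-trihydroxyacetophenone (gallacetophenone); 2 prenyl bromide (1-bromo-3-methylbut-2-ene)
Product: 3 1-[2,3-dihydroxy-4-(3-methylbut-2-en-1-yloxy)phenyl]ethan-1-one
Conditions: Li2CO3, DMF, 45 °C, Ar
Reagents that add atoms: none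
Why: Williamson ether synthesis in which the 4-OH, para to the acetyl group, is the most acidic phenol (the 2-OH is held in a hydrogen bond to the carbonyl oxygen and the 3-OH is not conjugated with it), so the weak base should form and alkylate only the 4-phenoxide.

Step 2
Reactants: 3 1-[2,3-dihydroxy-4-(3-methylbut-2-en-1-yloxy)phenyl]ethan-1-one
Product: 4 1-[2,3-bis(methoxymethoxy)-4-(3-methylbut-2-en-1-yloxy)phenyl]ethan-1-one
Conditions: NaH, MOMCl, DMF, 0 °C → rt
Reagents that add atoms: chloromethyl methyl ether (MOMCl), COCCl
Why: O-alkylation of both remaining phenoxides with a very reactive chloromethyl ether, the strong base being needed to break the chelate of the 2-OH, gives acetals that tolerate the heat and base of the following steps.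

Step 3
Reactants: 4 1-[2,3-bis(methoxymethoxy)-4-(3-methylbut-2-en-1-yloxy)phenyl]ethan-1-one
Product: 6 1-[4-hydroxy-2,3-bis(methoxymethoxy)-5-(2-methylbut-3-en-2-yl)phenyl]ethan-1-one, via ortho-dienone 5 (not isolated)
Conditions: PhNEt2, 190 °C, sealed tube, Ar
Reagents that add atoms: none
Why: Aromatic Claisen rearrangement, in which the [3,3] shift inverts the prenyl unit and delivers it as the 1,1-dimethylallyl group to C5, the only free ortho position (a shift to the blocked C3 is reversible), and tautomerisation of 5 makes the step irreversible while the basic solvent suppresses acid-induced cyclisation.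

Step 4
Reactants: 6 1-[4-hydroxy-2,3-bis(methoxymethoxy)-5-(2-methylbut-3-en-2-yl)phenyl]ethan-1-one
Product: 7 1-[4-methoxy-2,3-bis(methoxymethoxy)-5-(2-methylbut-3-en-2-yl)phenyl]ethan-1-one
Conditions: MeI, K2CO3, DMF, rt → 40 °C
Reagents that add atoms: iodomethane (MeI), CI
Why: Williamson methylation of a hindered but acidic (para-acyl) phenol with the smallest electrophile in a dipolar aprotic solvent.

Step 5
Reactants: 7 1-[4-methoxy-2,3-bis(methoxymethoxy)-5-(2-methylbut-3-en-2-yl)phenyl]ethan-1-one
Product: 9 2-bromo-1-[4-methoxy-2,3-bis(methoxymethoxy)-5-(2-methylbut-3-en-2-yl)phenyl]ethan-1-one, via trimethylsilyl enol ether 8 (not isolated)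
Conditions: LiN(SiMe3)2, Me3SiCl, THF, −78 °C; then NBS, −78 → 0 °C
Reagents that add atoms: N-bromosuccinimide (NBS), O=C1CCC(=O)N1Br; chlorotrimethylsilane (Me3SiCl), C[Si](C)(C)Cl (its silyl group is held only by 8)
Why: Enolisation at the only enolisable position with in situ silylation, followed by electrophilic bromination of the silyl enol ether, which is far more nucleophilic than the neopentyl-type terminal alkene or the arene, so neither Br2 nor HBr meets the alkene or the MOM groups.

Step 6
Reactants: 10 2,4-dihydroxybenzaldehyde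
Product: 11 2-hydroxy-4-(methoxymethoxy)benzaldehyde
Conditions: MOMCl (1 equiv), K2CO3, acetone, 0 °C → rt
Reagents that add atoms: chloromethyl methyl ether (MOMCl), COCCl
Why: Regioselective O-alkylation, since the 4-OH is the more acidic and accessible phenol while the 2-OH is held in a hydrogen bond to the formyl oxygen.

Step 7
Reactants: 9 2-bromo-1-[4-methoxy-2,3-bis(methoxymethoxy)-5-(2-methylbut-3-en-2-yl)phenyl]ethan-1-one; 11 2-hydroxy-4-(methoxymethoxy)benzaldehyde
Product: 12 4-(methoxymethoxy)-2-{2-[4-methoxy-2,3-bis(methoxymethoxy)-5-(2-methylbut-3-en-2-yl)phenyl]-2-oxoethoxy}benzaldehyde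
Conditions: K2CO3 (1 equiv), acetone, 0 °C → rt
Reagents that add atoms: none
Why: Williamson etherification by SN2 displacement at a highly activated α-bromoketone, run cold with a mild base so that ether formation outruns enolisation of the new O–CH2–C(=O) unit, the aldehyde being further deactivated toward aldol attack by its para MOM-oxy donor.

Step 8
Reactants: 12 4-(methoxymethoxy)-2-{2-[4-methoxy-2,3-bis(methoxymethoxy)-5-(2-methylbut-3-en-2-yl)phenyl]-2-oxoethoxy}benzaldehyde
Product: 14 (3R)-3-hydroxy-7-(methoxymethoxy)-3-[4-methoxy-2,3-bis(methoxymethoxy)-5-(2-methylbut-3-en-2-yl)phenyl]-2,3-dihydro-4H-chromen-4-one, via carbene-bound enaminol 13 (not isolated)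
Conditions: (5aR,10bS)-2-(pentafluorophenyl)-5a,10b-dihydro-4H,6H-indeno[2,1-b][1,2,4]triazolo[4,3-d][1,4]oxazin-2-ium tetrafluoroborate (10 mol %), Et3N (10 mol %), toluene, rt, Ar
Reagents that add atoms: none
Why: The triazolylidene freed by Et3N adds to the formyl group of 12, the only carbonyl that bears a hydrogen, and a proton shift gives enaminol 13, whose former formyl carbon is now nucleophilic; this carbon attacks the 1,6-related aryl ketone with transfer of the enol proton, and loss of the carbene leaves the C4 ketone next to the new C3 carbinol. The closest known reaction type is the enantioselective intramolecular crossed aldehyde–ketone benzoin reaction of 2-(2-aryl-2-oxoethoxy)benzaldehydes, which gives 3-aryl-3-hydroxychroman-4-ones. Ring C closes in the 6-(enolexo)-exo-trig mode. The single new stereocenter C3 is under catalyst control: the indane blocks one face of the planar enaminol, while the enol O–H···O=C hydrogen bond and the short O–CH2 tether orient the ketone so that its Si face meets the open face with ring B lying over the azole, which should give the (R)-carbinol. The step needs carbene addition to win over base-induced aldol condensation of the acidic O–CH2–C(=O) unit onto the aldehyde, which is secured by the electron-poor N-C6F5 azolium (a weak amine in catalytic amount suffices) and by the donor-deactivated aldehyde. Intermolecular homo-benzoin coupling is disfavoured by the tether, and the MOM groups remove the phenolic protons that would quench the carbene or deactivate the ketone by chelation.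

Step 9
Reactants: 14 (3R)-3-hydroxy-7-(methoxymethoxy)-3-[4-methoxy-2,3-bis(methoxymethoxy)-5-(2-methylbut-3-en-2-yl)phenyl]-2,3-dihydro-4H-chromen-4-one
Product: 15 (3R)-3-[2,3-dihydroxy-4-methoxy-5-(2-methylbut-3-en-2-yl)phenyl]-3,7-dihydroxy-2,3-dihydro-4H-chromen-4-one (target)
Conditions: HCl (cat.), MeOH, 40 °C, Ar
Reagents that add atoms: none
Why: Acid-catalysed transacetalisation of the three phenolic MOM ethers to dimethoxymethane, tolerated because the tertiary carbinol is α to a carbonyl group and resists ionisation, C3 has no hydrogen to enolise, and the monosubstituted alkene sits next to a methyl ether rather than a free phenol and so should neither protonate nor cyclise under such mild acid.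

## Compound list

1 | 2',3',4'-trihydroxyacetophenone (gallacetophenone) | CC(=O)c1ccc(O)c(O)c1O | starting material
2 | prenyl bromide (1-bromo-3-methylbut-2-ene) | CC(C)=CCBr | starting material
3 | 1-[2,3-dihydroxy-4-(3-methylbut-2-en-1-yloxy)phenyl]ethan-1-one | CC(=O)c1ccc(OCC=C(C)C)c(O)c1O | intermediate
4 | 1-[2,3-bis(methoxymethoxy)-4-(3-methylbut-2-en-1-yloxy)phenyl]ethan-1-one | CC(=O)c1ccc(OCC=C(C)C)c(OCOC)c1OCOC | intermediate
5 | 4-acetyl-2,3-bis(methoxymethoxy)-6-(2-methylbut-3-en-2-yl)cyclohexa-2,4-dien-1-one (racemic, not isolated) | C=CC(C)(C)C1C=C(C(C)=O)C(OCOC)=C(OCOC)C1=O | intermediate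
6 | 1-[4-hydroxy-2,3-bis(methoxymethoxy)-5-(2-methylbut-3-en-2-yl)phenyl]ethan-1-one | C=CC(C)(C)c1cc(C(C)=O)c(OCOC)c(OCOC)c1O | intermediate
7 | 1-[4-methoxy-2,3-bis(methoxymethoxy)-5-(2-methylbut-3-en-2-yl)phenyl]ethan-1-one | C=CC(C)(C)c1cc(C(C)=O)c(OCOC)c(OCOC)c1OC | intermediate
8 | trimethylsilyl enol ether of 7 (not isolated) | C=CC(C)(C)c1cc(C(=C)O[Si](C)(C)C)c(OCOC)c(OCOC)c1OC | intermediate
9 | 2-bromo-1-[4-methoxy-2,3-bis(methoxymethoxy)-5-(2-methylbut-3-en-2-yl)phenyl]ethan-1-one | C=CC(C)(C)c1cc(C(=O)CBr)c(OCOC)c(OCOC)c1OC | intermediate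
10 | 2,4-dihydroxybenzaldehyde | O=Cc1ccc(O)cc1O | starting material
11 | 2-hydroxy-4-(methoxymethoxy)benzaldehyde | O=Cc1ccc(OCOC)cc1O | intermediate
12 | 4-(methoxymethoxy)-2-{2-[4-methoxy-2,3-bis(methoxymethoxy)-5-(2-methylbut-3-en-2-yl)phenyl]-2-oxoethoxy}benzaldehyde | C=CC(C)(C)c1cc(C(=O)COc2cc(OCOC)ccc2C=O)c(OCOC)c(OCOC)c1OC | intermediate
13 | (E)-enaminol from 12 and the (5aR,10bS)-triazolylidene (not isolated) | O/C(c1ccc(OCOC)cc1OCC(=O)c1cc(C(C)(C)C=C)c(OC)c(OCOC)c1OCOC)=C1/N(c2c(F)c(F)c(F)c(F)c2F)N=C2CO[C@@H]3Cc4ccccc4[C@@H]3N12 | intermediate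
14 | (3R)-3-hydroxy-7-(methoxymethoxy)-3-[4-methoxy-2,3-bis(methoxymethoxy)-5-(2-methylbut-3-en-2-yl)phenyl]-2,3-dihydro-4H-chromen-4-one | C=CC(C)(C)c1cc([C@@]2(O)COc3cc(OCOC)ccc3C2=O)c(OCOC)c(OCOC)c1OC | intermediate
15 | (3R)-3-[2,3-dihydroxy-4-methoxy-5-(2-methylbut-3-en-2-yl)phenyl]-3,7-dihydroxy-2,3-dihydro-4H-chromen-4-one | C=CC(C)(C)c1cc([C@@]2(O)COc3cc(O)ccc3C2=O)c(O)c(O)c1OC | target

Total step count: 9. Longest linear sequence: 8 (steps 1, 2, 3, 4, 5, 7, 8, 9).

## Steps most likely to fail

**Step 8.**
- Risk: facial selectivity may be poor at the ortho-substituted, hindered aryl ketone. Enantiopurity may also erode through reversible ring opening on long contact with the carbene.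
- Fallback (stereochemistry by resolution instead of catalyst control): it sets out from 12 and comes back at 14.
- 12 is cyclised with the achiral carbene from 2-(pentafluorophenyl)-6,7-dihydro-5H-pyrrolo[2,1-c][1,2,4]triazol-2-ium tetrafluoroborate and Et3N in toluene. This gives the racemic tris-MOM 3-hydroxyisoflavanone F1.
- Preparative HPLC on a polysaccharide-based chiral stationary phase then separates 14 from the (3S)-tris-MOM 3-hydroxyisoflavanone F2.

**Step 3.**
- Risk: at the temperature needed, the prenyl group may be lost by ionisation. The first-formed phenol may also react on by abnormal Claisen rearrangement or by cyclisation onto the alkene.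
- Fallback (cross-coupling instead of a sigmatropic shift): it sets out from 1 and comes back at 7.
- 1 is methylated at the 4-OH (MeI, Li2CO3, DMF) to 1-(2,3-dihydroxy-4-methoxyphenyl)ethan-1-one F3.
- Both remaining phenols are protected (NaH, MOMCl, DMF) to 1-[4-methoxy-2,3-bis(methoxymethoxy)phenyl]ethan-1-one F4.
- Bromination with NBS in MeCN should occur at C5, which is ortho to OMe, para to the 2-O substituent and meta to the acetyl group. It gives 1-[5-bromo-4-methoxy-2,3-bis(methoxymethoxy)phenyl]ethan-1-one F5.
- A branch-selective (γ-selective) Suzuki–Miyaura coupling of F5 with prenylboronic acid pinacol ester then gives 7. The conditions are Pd(OAc)2, a bulky biarylphosphine chosen for the branched product, K3PO4 and THF/H2O.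

**Step 7.**
- Risk: the product may undergo base-induced intramolecular aldol condensation as it forms (the Rap–Stoermer pathway).
- Fallback (neutral redox condensation instead of phenoxide alkylation): it sets out from 7 and comes back at 12.
- 7 is converted into 8 as in step 5.
- 8 is submitted to a Rubottom oxidation (mCPBA, NaHCO3, CH2Cl2, −20 °C, then mild desilylation). The silyl enol ether should react well before the terminal alkene. The product is 2-hydroxy-1-[4-methoxy-2,3-bis(methoxymethoxy)-5-(2-methylbut-3-en-2-yl)phenyl]ethan-1-one F6.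
- F6 is coupled with 11 in a Mitsunobu reaction (PPh3, DIAD, toluene, 0 °C) to give 12.

## Further compounds

F1 | step 8 | racemic 3-hydroxy-7-(methoxymethoxy)-3-[4-methoxy-2,3-bis(methoxymethoxy)-5-(2-methylbut-3-en-2-yl)phenyl]-2,3-dihydro-4H-chromen-4-one | C=CC(C)(C)c1cc(C2(O)COc3cc(OCOC)ccc3C2=O)c(OCOC)c(OCOC)c1OC
F2 | step 8 | (3S)-3-hydroxy-7-(methoxymethoxy)-3-[4-methoxy-2,3-bis(methoxymethoxy)-5-(2-methylbut-3-en-2-yl)phenyl]-2,3-dihydro-4H-chromen-4-one | C=CC(C)(C)c1cc([C@]2(O)COc3cc(OCOC)ccc3C2=O)c(OCOC)c(OCOC)c1OC
F3 | step 3 | 1-(2,3-dihydroxy-4-methoxyphenyl)ethan-1-one | CC(=O)c1ccc(OC)c(O)c1O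
F4 | step 3 | 1-[4-methoxy-2,3-bis(methoxymethoxy)phenyl]ethan-1-one | CC(=O)c1ccc(OC)c(OCOC)c1OCOC
F5 | step 3 | 1-[5-bromo-4-methoxy-2,3-bis(methoxymethoxy)phenyl]ethan-1-one | CC(=O)c1cc(Br)c(OC)c(OCOC)c1OCOC
F6 | step 7 | 2-hydroxy-1-[4-methoxy-2,3-bis(methoxymethoxy)-5-(2-methylbut-3-en-2-yl)phenyl]ethan-1-one | C=CC(C)(C)c1cc(C(=O)CO)c(OCOC)c(OCOC)c1OC
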